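Ring A is read as an acylresorcinol: C4a bears the acyl carbon, O8a lies ortho and O7 para to it, C6 and C8 bear the prenyl groups and C5 is unsubstituted. Disconnecting C5–C6 and C4a–C8a leads to a 1-methoxy-1,3-bis(trimethylsilyloxy)diene made from methyl 2,4-diprenylacetoacetate (C6, C7, C8, C8a with both prenyl groups and both oxygens) and to but-3-yn-2-one (C5, C4a, C4, C3). A single [4+2] benzannulation with loss of methanol should give the complete ring A at the aromatic oxidation level, so that no phenol is ever prenylated. Ring C is then closed as a chromone and C2 is set by a rhodium-catalysed asymmetric 1,4-addition of the ring B boronic acid.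

Key step: step 5

Assumption: metal enolates, phenoxides and catalyst-bound species count as forms of the numbered compounds and carry no numbers; should the (S) ligand of step 8 give the 2R series, its (R) antipode is used.

Step 1
Reactants: 1 methyl acetoacetate; 2 prenyl bromide (1-bromo-3-methylbut-2-ene)
Product: 3 methyl 7-methyl-3-oxooct-6-enoate
Conditions: NaH, THF, 0 °C; n-BuLi, 0 °C; 2, 0 → 20 °C; aq NH4Cl
Reagents that add atoms: none
Why: γ-Alkylation of an acetoacetate dianion: the second deprotonation creates the more nucleophilic C4 carbanion, which alone attacks the primary carbon of the allylic bromide (SN2) and leaves the C2 enolate untouched.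

Step 2
Reactants: 3 methyl 7-methyl-3-oxooct-6-enoate; 2 prenyl bromide
Product: 4 methyl 7-methyl-2-(3-methylbut-2-en-1-yl)-3-oxooct-6-enoate (racemic at C2)
Conditions: NaH, THF, 0 °C; 2, 0 → 20 °C
Reagents that add atoms: none
Why: Alkylation of a β-keto ester monoenolate: the sodium enolate should react with the soft allylic bromide at carbon, one equivalent each of base and halide limits double alkylation, and the new C2 centre is planarised in the next step.

Step 3
Reactants: 4 methyl 7-methyl-2-(3-methylbut-2-en-1-yl)-3-oxooct-6-enoate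
Product: 5 methyl 7-methyl-2-(3-methylbut-2-en-1-yl)-3-(trimethylsilyloxy)octa-2,6-dienoate (2E/2Z mixture)
Conditions: Me3SiCl, Et3N, toluene, 20 °C
Reagents that add atoms: chlorotrimethylsilane, C[Si](C)(C)Cl
Why: Soft enolisation and O-silylation of a β-keto ester traps the conjugated enol as its silyl ether; the geometric mixture does not matter because both isomers give the same dienolate.

Step 4
Reactants: 5 methyl 7-methyl-2-(3-methylbut-2-en-1-yl)-3-(trimethylsilyloxy)octa-2,6-dienoate
Product: 6 1-methoxy-2,4-bis(3-methylbut-2-en-1-yl)-1,3-bis(trimethylsilyloxy)buta-1,3-diene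
Conditions: LiN(i-Pr)2, THF, −78 °C; Me3SiCl, −78 → 20 °C
Reagents that add atoms: chlorotrimethylsilane, C[Si](C)(C)Cl
Why: Kinetic γ-deprotonation of the β-silyloxy enoate at C4 gives the extended ester dienolate, which the chlorosilane traps at oxygen (silyl ketene acetal formation); the moisture-sensitive diene is used crude.

Step 5
Reactants: 6 1-methoxy-2,4-bis(3-methylbut-2-en-1-yl)-1,3-bis(trimethylsilyloxy)buta-1,3-diene; 7 but-3-yn-2-one
Product: 10 1-[2,4-dihydroxy-3,5-bis(3-methylbut-2-en-1-yl)phenyl]ethanone, via cyclohexadiene cycloadduct 8 (not isolated), via bis(trimethylsilyl) ether 9 (not isolated)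
Conditions: toluene, 0 → 60 °C; then 1 M HCl, THF, 20 °C
Reagents that add atoms: none
Why: The electron-rich diene 6 and the electron-poor ynone 7 should combine in a Diels–Alder reaction of normal electron demand (concerted but asynchronous; in the polar limit a Mukaiyama–Michael addition of the diene terminus followed by attack of the resulting allenolate on the activated ester carbon), forming the C5–C6 and C4a–C8a bonds of cycloadduct 8. The closest known reaction type is the benzannulation of 1-alkoxy-1,3-bis(silyloxy)-1,3-dienes with propiolates and alkynones, which gives hydroxybenzoates and acylresorcinols. Ring A, the only ring closed, arises by intermolecular [4+2] cycloaddition (6-exo-trig closure in the stepwise limit); 8 then loses methanol across C8a and C6 to give arene 9, and the dilute acid work-up hydrolyses both aryl silyl ethers. The sp3 centres at C6 and C8a of 8 are erased on aromatisation, so no stereocontrol is needed and the diene geometry does not affect the outcome. The one selectivity required is regiochemical: the oxygen-free diene terminus (future C6) carries the largest HOMO coefficient and pairs with the unsubstituted β-carbon of 7 (future C5), which places the acetyl group ortho to O8a and para to O7. Methanol and not silanol should leave the mixed acetal carbon, because the silylated oxygen stays on carbon as the emerging phenol oxygen, as in related annulations that end in free ortho-hydroxy groups.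

Step 6
Reactants: 10 1-[2,4-dihydroxy-3,5-bis(3-methylbut-2-en-1-yl)phenyl]ethanone
Product: 11 1-[2-hydroxy-4-(methoxymethoxy)-3,5-bis(3-methylbut-2-en-1-yl)phenyl]ethanone
Conditions: MOMCl, i-Pr2NEt, CH2Cl2, 0 → 20 °C
Reagents that add atoms: chloromethyl methyl ether, COCCl
Why: Williamson-type O-alkylation of a phenol: O2 is held in a hydrogen bond to the acetyl carbonyl, so only the non-chelated, more acidic O4 (the later O7) should be converted into its methoxymethyl ether.

Step 7
Reactants: 11 1-[2-hydroxy-4-(methoxymethoxy)-3,5-bis(3-methylbut-2-en-1-yl)phenyl]ethanone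
Product: 13 7-(methoxymethoxy)-6,8-bis(3-methylbut-2-en-1-yl)-4H-chromen-4-one, via enaminone 12 (not isolated)
Conditions: Me2NCH(OMe)2, toluene, 95 °C; then AcOH, 50 °C
Reagents that add atoms: N,N-dimethylformamide dimethyl acetal, COC(OC)N(C)C
Why: Enaminone route to chromones: the amide acetal condenses with the acetyl CH3 to the vinylogous amide 12, and under weak acid the phenol adds to its β-carbon (6-endo-trig addition–elimination) with loss of dimethylamine, conditions that aryl methoxymethyl ethers and prenyl alkenes should tolerate.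

Step 8
Reactants: 13 7-(methoxymethoxy)-6,8-bis(3-methylbut-2-en-1-yl)-4H-chromen-4-one; 14 [4-(methoxymethoxy)phenyl]boronic acid
Product: 15 (2S)-7-(methoxymethoxy)-2-[4-(methoxymethoxy)phenyl]-6,8-bis(3-methylbut-2-en-1-yl)-2,3-dihydro-4H-chromen-4-one
Conditions: [RhOH(cod)]2 (cat.), (S)-MeO-F12-BIPHEP [(S)-2,2'-bis[bis(3,4,5-trifluorophenyl)phosphino]-6,6'-dimethoxy-1,1'-biphenyl] (cat.), toluene–H2O, 30 °C
Reagents that add atoms: none
Why: Hayashi–Miyaura asymmetric 1,4-addition: transmetalation of 14 to the hydroxorhodium–bisphosphine complex gives an aryl–rhodium species that inserts the chromone C2=C3 bond, and hydrolysis of the rhodium enolate releases the flavanone; the C2 stereocentre is set by the catalyst, the (S)-biaryl bisphosphine being expected, by the model that holds for cyclic Z-enones, to deliver the aryl group to the Re face of C2 (2S), while the electron-poor ligand speeds insertion into the vinylogous ester and the base-free medium with a protected ring B phenol keeps ring C closed.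

Step 9
Reactants: 15 (2S)-7-(methoxymethoxy)-2-[4-(methoxymethoxy)phenyl]-6,8-bis(3-methylbut-2-en-1-yl)-2,3-dihydro-4H-chromen-4-one
Product: 18 (2S)-7-hydroxy-2-(4-hydroxyphenyl)-6,8-bis(3-methylbut-2-en-1-yl)-2,3-dihydro-4H-chromen-4-one, via flavanone 7-MOM ether 16 (not isolated), via flavanone 4'-MOM ether 17 (not isolated)
Conditions: HCl (1 M in MeOH), 20 → 40 °C; NaHCO3 quench
Reagents that add atoms: none
Why: Acid-catalysed transacetalisation of the two aryl methoxymethyl ethers to dimethoxymethane in methanol, a standard release of prenylated phenols at moderate temperature; ring C and the C2 stereocentre are not involved because no base is present to trigger retro-oxa-Michael opening.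

Compound list
1 | methyl acetoacetate | COC(=O)CC(C)=O | starting material
2 | prenyl bromide (1-bromo-3-methylbut-2-ene) | CC(C)=CCBr | starting material
3 | methyl 7-methyl-3-oxooct-6-enoate | COC(=O)CC(=O)CCC=C(C)C | intermediate
4 | methyl 7-methyl-2-(3-methylbut-2-en-1-yl)-3-oxooct-6-enoate (racemic) | COC(=O)C(CC=C(C)C)C(=O)CCC=C(C)C | intermediate
5 | methyl 7-methyl-2-(3-methylbut-2-en-1-yl)-3-(trimethylsilyloxy)octa-2,6-dienoate (2E/2Z mixture) | COC(=O)C(CC=C(C)C)=C(CCC=C(C)C)O[Si](C)(C)C | intermediate
6 | 1-methoxy-2,4-bis(3-methylbut-2-en-1-yl)-1,3-bis(trimethylsilyloxy)buta-1,3-diene (geometric mixture) | COC(O[Si](C)(C)C)=C(CC=C(C)C)C(O[Si](C)(C)C)=CCC=C(C)C | intermediate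
7 | but-3-yn-2-one | CC(=O)C#C | starting material
8 | 1-[6-methoxy-3,5-bis(3-methylbut-2-en-1-yl)-4,6-bis(trimethylsilyloxy)cyclohexa-1,4-dien-1-yl]ethanone (diastereomer mixture) | COC1(O[Si](C)(C)C)C(CC=C(C)C)=C(O[Si](C)(C)C)C(CC=C(C)C)C=C1C(C)=O | intermediate
9 | 1-[3,5-bis(3-methylbut-2-en-1-yl)-2,4-bis(trimethylsilyloxy)phenyl]ethanone | CC(=O)c1cc(CC=C(C)C)c(O[Si](C)(C)C)c(CC=C(C)C)c1O[Si](C)(C)C | intermediate
10 | 1-[2,4-dihydroxy-3,5-bis(3-methylbut-2-en-1-yl)phenyl]ethanone | CC(=O)c1cc(CC=C(C)C)c(O)c(CC=C(C)C)c1O | intermediate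
11 | 1-[2-hydroxy-4-(methoxymethoxy)-3,5-bis(3-methylbut-2-en-1-yl)phenyl]ethanone | CC(=O)c1cc(CC=C(C)C)c(OCOC)c(CC=C(C)C)c1O | intermediate
12 | (E)-3-(dimethylamino)-1-[2-hydroxy-4-(methoxymethoxy)-3,5-bis(3-methylbut-2-en-1-yl)phenyl]prop-2-en-1-one | CN(C)/C=C/C(=O)c1cc(CC=C(C)C)c(OCOC)c(CC=C(C)C)c1O | intermediate
13 | 7-(methoxymethoxy)-6,8-bis(3-methylbut-2-en-1-yl)-4H-chromen-4-one | O=c1ccoc2c(CC=C(C)C)c(OCOC)c(CC=C(C)C)cc12 | intermediate
14 | [4-(methoxymethoxy)phenyl]boronic acid | COCOc1ccc(B(O)O)cc1 | starting material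
15 | (2S)-7-(methoxymethoxy)-2-[4-(methoxymethoxy)phenyl]-6,8-bis(3-methylbut-2-en-1-yl)-2,3-dihydro-4H-chromen-4-one | CC(C)=CCc1cc2c(c(CC=C(C)C)c1OCOC)O[C@H](c1ccc(OCOC)cc1)CC2=O | intermediate
16 | (2S)-2-(4-hydroxyphenyl)-7-(methoxymethoxy)-6,8-bis(3-methylbut-2-en-1-yl)-2,3-dihydro-4H-chromen-4-one | CC(C)=CCc1cc2c(c(CC=C(C)C)c1OCOC)O[C@H](c1ccc(O)cc1)CC2=O | intermediate
17 | (2S)-7-hydroxy-2-[4-(methoxymethoxy)phenyl]-6,8-bis(3-methylbut-2-en-1-yl)-2,3-dihydro-4H-chromen-4-one | CC(C)=CCc1cc2c(c(CC=C(C)C)c1O)O[C@H](c1ccc(OCOC)cc1)CC2=O | intermediate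
18 | (2S)-7-hydroxy-2-(4-hydroxyphenyl)-6,8-bis(3-methylbut-2-en-1-yl)-2,3-dihydro-4H-chromen-4-one | CC(C)=CCc1cc2c(c(CC=C(C)C)c1O)O[C@H](c1ccc(O)cc1)CC2=O | target

Total step count: 9. Longest linear sequence: 9 steps (1 → 18); 2, 7 and 14 are purchased.

Steps most likely to fail

Step 5. The ynone may oligomerise or the diene may hydrolyse before the cycloaddition. Ring closure may be slow because the diene terminus is substituted. The mixed acetal may collapse with loss of silanol, which would leave O8a methylated. Fallback: setting out from 2, purchased 2,4-dihydroxyacetophenone (CC(=O)c1ccc(O)cc1O) is C-prenylated twice on the ring with 2 in aqueous KOH at 0 → 20 °C (nuclear prenylation of a resorcinol phenoxide). This should give 10 together with the mono-prenylated ketones 1-[2,4-dihydroxy-3-(3-methylbut-2-en-1-yl)phenyl]ethanone F1 and 1-[2,4-dihydroxy-5-(3-methylbut-2-en-1-yl)phenyl]ethanone F2. These are separated by chromatography and resubmitted to the same conditions. The route is rejoined at 10, at the price of a regioisomer separation.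

Step 8. Insertion of the electron-rich, fully substituted chromone into the aryl–rhodium bond may be slow, protodeboronation may consume 14, and facial discrimination may be insufficient. Fallback: setting out from 11, Claisen–Schmidt condensation with purchased 4-(methoxymethoxy)benzaldehyde (COCOc1ccc(C=O)cc1; KOH, EtOH–H2O, 20 °C) should give (E)-1-[2-hydroxy-4-(methoxymethoxy)-3,5-bis(3-methylbut-2-en-1-yl)phenyl]-3-[4-(methoxymethoxy)phenyl]prop-2-en-1-one F3. NaOAc in refluxing EtOH should close ring C by oxa-Michael addition to racemic 7-(methoxymethoxy)-2-[4-(methoxymethoxy)phenyl]-6,8-bis(3-methylbut-2-en-1-yl)-2,3-dihydro-4H-chromen-4-one F4. Kinetic resolution by Noyori-type asymmetric transfer hydrogenation (RuCl[(R,R)-TsDPEN](p-cymene), HCO2H–Et3N, EtOAc, 20 °C) should reduce the 2R enantiomer to (2R,4R)-7-(methoxymethoxy)-2-[4-(methoxymethoxy)phenyl]-6,8-bis(3-methylbut-2-en-1-yl)-3,4-dihydro-2H-chromen-4-ol F5, which is removed by chromatography. The unreacted 2S ketone is 15, where the route is rejoined.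

Step 9. The freed O7 phenol may add under acid to a neighbouring prenyl alkene (dimethylchroman formation), the alkenes may undergo solvolytic addition, and configuration may erode by reversible opening of ring C. Fallback: a line free of protecting groups and of acid, setting out from 10. Claisen–Schmidt condensation with purchased 4-hydroxybenzaldehyde (O=Cc1ccc(O)cc1) in concentrated aqueous KOH–EtOH at 20 °C should give (E)-1-[2,4-dihydroxy-3,5-bis(3-methylbut-2-en-1-yl)phenyl]-3-(4-hydroxyphenyl)prop-2-en-1-one F6. NaOAc in refluxing EtOH should cyclise it to racemic 7-hydroxy-2-(4-hydroxyphenyl)-6,8-bis(3-methylbut-2-en-1-yl)-2,3-dihydro-4H-chromen-4-one F7. Preparative chromatography on a polysaccharide chiral stationary phase should then deliver 18, where the route is rejoined. The (2R)-7-hydroxy-2-(4-hydroxyphenyl)-6,8-bis(3-methylbut-2-en-1-yl)-2,3-dihydro-4H-chromen-4-one F8 is re-equilibrated to F7 with NaOAc in hot EtOH and recycled.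

Further compounds
F1 | step 5 | 1-[2,4-dihydroxy-3-(3-methylbut-2-en-1-yl)phenyl]ethanone | CC(=O)c1ccc(O)c(CC=C(C)C)c1O
F2 | step 5 | 1-[2,4-dihydroxy-5-(3-methylbut-2-en-1-yl)phenyl]ethanone | CC(=O)c1cc(CC=C(C)C)c(O)cc1O
F3 | step 8 | (E)-1-[2-hydroxy-4-(methoxymethoxy)-3,5-bis(3-methylbut-2-en-1-yl)phenyl]-3-[4-(methoxymethoxy)phenyl]prop-2-en-1-one | COCOc1ccc(/C=C/C(=O)c2cc(CC=C(C)C)c(OCOC)c(CC=C(C)C)c2O)cc1
F4 | step 8 | racemic 7-(methoxymethoxy)-2-[4-(methoxymethoxy)phenyl]-6,8-bis(3-methylbut-2-en-1-yl)-2,3-dihydro-4H-chromen-4-one | COCOc1ccc(C2CC(=O)c3cc(CC=C(C)C)c(OCOC)c(CC=C(C)C)c3O2)cc1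
F5 | step 8 | (2R,4R)-7-(methoxymethoxy)-2-[4-(methoxymethoxy)phenyl]-6,8-bis(3-methylbut-2-en-1-yl)-3,4-dihydro-2H-chromen-4-ol | COCOc1ccc([C@H]2C[C@@H](O)c3cc(CC=C(C)C)c(OCOC)c(CC=C(C)C)c3O2)cc1
F6 | step 9 | (E)-1-[2,4-dihydroxy-3,5-bis(3-methylbut-2-en-1-yl)phenyl]-3-(4-hydroxyphenyl)prop-2-en-1-one | O=C(/C=C/c1ccc(O)cc1)c1cc(CC=C(C)C)c(O)c(CC=C(C)C)c1O
F7 | step 9 | racemic 7-hydroxy-2-(4-hydroxyphenyl)-6,8-bis(3-methylbut-2-en-1-yl)-2,3-dihydro-4H-chromen-4-one | CC(C)=CCc1cc2c(c(CC=C(C)C)c1O)OC(c1ccc(O)cc1)CC2=O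
F8 | step 9 | (2R)-7-hydroxy-2-(4-hydroxyphenyl)-6,8-bis(3-methylbut-2-en-1-yl)-2,3-dihydro-4H-chromen-4-one | CC(C)=CCc1cc2c(c(CC=C(C)C)c1O)O[C@@H](c1ccc(O)cc1)CC2=O
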